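The p-menthane ring (C1 ketone, C2 bearing CH2O, C3, C4 acyloxy carbinol, C5 isopropyl carbon, C6 carbinol) is split into two three-carbon halves, C2–C3–C4 and C5–C6–C1. The key step exploits the matched 1,3-polarity of these halves. An enal-derived dienamine is nucleophilic at C2 and C4, while 4-methylpent-2-enal is electrophilic at C1 and C5. One amine-catalysed formal [3+3] cycloaddition of two achiral, acyclic enals therefore closes the carbocycle, forms C4–C5 and C1–C2, and sets C4 and C5. The precursor pair is (E)-4-(tigloyloxy)but-2-enal and (E)-4-methylpent-2-enal. Redox adjustment, one acylation and a substrate-controlled α′-hydroxylation at C6 finish the synthesis.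

Key step: step 2

Remark: ring atoms keep the numbering C1–C6 of the overview (C7 = exocyclic CH2O carbon) in every intermediate; tiglate/tigloyl means (E)-2-methylbut-2-enoate/-enoyl; the C1 carbinol of 6, 7 and 9 is drawn as the expected epimer, and both epimers converge in step 5; compounds 1, 2, 4 and 8 are taken as commercial.

Step 1
Reactants: 1 allyl tiglate; 2 (E)-crotonaldehyde
Product: 3 (E)-4-oxobut-2-en-1-yl tiglate [(E)-4-(tigloyloxy)but-2-enal]
Conditions: RuCl2(=CH-C6H4-2-OiPr)(SIMes) (second-generation Hoveyda–Grubbs catalyst, 3 mol %), 2 (4 equiv), CH2Cl2, 40 °C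
Reagents that add atoms: none
Why: Olefin cross-metathesis couples the terminal allyl alkene with crotonaldehyde (an acrolein surrogate) with loss of propene to give the thermodynamic E-enal, while the trisubstituted, electron-poor tiglate alkene does not engage the ruthenium carbene.

Step 2
Reactants: 3 (E)-4-oxobut-2-en-1-yl tiglate; 4 (E)-4-methylpent-2-enal
Product: 6 (3R,4S,6S)-6-hydroxy-4-isopropyl-3-(tigloyloxy)cyclohex-1-ene-1-carbaldehyde, via acyclic Michael adduct 5 (not isolated)
Conditions: (S)-α,α-diphenylprolinol trimethylsilyl ether (20 mol %), PhCO2H (20 mol %), H2O (2 equiv), 4 (3 equiv), DMF, −10 °C, 3 added slowly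
Reagents that add atoms: none
Why: The amine converts 3 (its γ-hydrogens acidified by the acyloxy group) into a 1-amino-4-acyloxybutadiene and 4 into an E-iminium ion; the dienamine γ-carbon C4 adds to the iminium β-carbon C5 (vinylogous Michael addition), the C1 enamine is hydrolysed to give 5, and the re-formed dienamine then attacks the free C1 aldehyde through its α-carbon C2 before γ-protonation and hydrolysis return the conjugated enal and the catalyst. The closest known reaction type is the secondary-amine-catalysed formal [3+3] cycloaddition of two α,β-unsaturated aldehydes (vinylogous Michael addition followed by an intramolecular Morita–Baylis–Hillman-type aldol), which gives 6-hydroxycyclohex-1-enecarbaldehydes. The only ring closes in a 6-(enolexo)-exo-trig aldol mode. C5 is set by the catalyst, whose CPh2(OSiMe3) group shields one face of the s-trans E-iminium ion so that C4 arrives on the open face; C4 is set last, because in the ring dienamine A(1,2) strain against the C4 acyloxy group forces the isopropyl group axial and the proton enters anti to it, leaving the tiglate cis to isopropyl; the C1 carbinol should form 1,3-cis to isopropyl and is erased in step 5. The step needs cross- over self-condensation and aldol closure over Mannich closure (C6 onto C7, formal [4+2]). The first is secured by the tertiary, slowly removed γ-hydrogen of 4, its excess and the slow addition of 3; the second by water and acid, which hydrolyse the C1 enamine, and by the isopropyl group next to C6, which hinders bond formation there.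

Step 3
Reactants: 6 (3R,4S,6S)-6-hydroxy-4-isopropyl-3-(tigloyloxy)cyclohex-1-ene-1-carbaldehyde
Product: 7 (1R,4S,6S)-4-hydroxy-3-(hydroxymethyl)-6-isopropylcyclohex-2-en-1-yl tiglate
Conditions: NaBH4, CeCl3·7H2O, MeOH, −40 °C
Reagents that add atoms: none
Why: The Luche reduction should reduce the enal carbonyl in 1,2-fashion and leave the tiglate ester, its alkene and all stereocentres untouched.

Step 4
Reactants: 7 (1R,4S,6S)-4-hydroxy-3-(hydroxymethyl)-6-isopropylcyclohex-2-en-1-yl tiglate; 8 tigloyl chloride
Product: 9 (1R,4S,6S)-4-hydroxy-6-isopropyl-3-[(tigloyloxy)methyl]cyclohex-2-en-1-yl tiglate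
Conditions: 8 (1.05 equiv), 2,4,6-collidine, CH2Cl2, −78 to −30 °C
Reagents that add atoms: none
Why: In this site-selective esterification, at low temperature with a hindered pyridine base, the acid chloride should acylate the unhindered primary allylic C7 hydroxyl much faster than the secondary ring hydroxyl at C1.

Step 5
Reactants: 9 (1R,4S,6S)-4-hydroxy-6-isopropyl-3-[(tigloyloxy)methyl]cyclohex-2-en-1-yl tiglate
Product: 10 (4R,5S)-5-isopropyl-4-(tigloyloxy)-2-[(tigloyloxy)methyl]cyclohex-2-en-1-one
Conditions: Dess–Martin periodinane, CH2Cl2, 0 °C to rt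
Reagents that add atoms: none
Why: The Dess–Martin oxidation converts the remaining secondary allylic alcohol into the enone without base, which avoids loss of the C4 tiglate and converges both C1 epimers on one compound.

Step 6
Reactants: 10 (4R,5S)-5-isopropyl-4-(tigloyloxy)-2-[(tigloyloxy)methyl]cyclohex-2-en-1-one
Product: 12 (4S,5R,6R)-6-hydroxy-5-isopropyl-4-(tigloyloxy)-2-[(tigloyloxy)methyl]cyclohex-2-en-1-one (target), via sodium dienolate 11 (not isolated)
Conditions: NaN(SiMe3)2, THF, −78 °C; 2-(phenylsulfonyl)-3-phenyloxaziridine, −78 °C; AcOH quench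
Reagents that add atoms: 2-(phenylsulfonyl)-3-phenyloxaziridine, O=S(=O)(c1ccccc1)N1OC1c1ccccc1
Why: In this Davis oxidation of a kinetic cross-conjugated enolate, the hindered amide base removes an α′-hydrogen at C6 and the oxaziridine should deliver oxygen to the face opposite both the C5 isopropyl group and the pseudoaxial C4 tiglate, which sets the C6 hydroxyl trans to isopropyl (6R).

Compound list
1 | allyl tiglate (prop-2-en-1-yl (E)-2-methylbut-2-enoate) | C/C=C(\C)C(=O)OCC=C | starting material
2 | (E)-crotonaldehyde | C/C=C/C=O | starting material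
3 | (E)-4-oxobut-2-en-1-yl tiglate | C/C=C(\C)C(=O)OC/C=C/C=O | intermediate
4 | (E)-4-methylpent-2-enal | CC(C)/C=C/C=O | starting material
5 | (2E,5S)-5-isopropyl-1,7-dioxohept-2-en-4-yl tiglate (either configuration at the acyloxy carbon C4, which is reset during ring closure; not isolated) | O=C/C=C/C(OC(=O)/C(C)=C/C)[C@H](C(C)C)CC=O | intermediate
6 | (3R,4S,6S)-6-hydroxy-4-isopropyl-3-(tigloyloxy)cyclohex-1-ene-1-carbaldehyde | O=CC1=C[C@H](OC(=O)/C(C)=C/C)[C@H](C(C)C)C[C@@H]1O | intermediate
7 | (1R,4S,6S)-4-hydroxy-3-(hydroxymethyl)-6-isopropylcyclohex-2-en-1-yl tiglate | OCC1=C[C@H](OC(=O)/C(C)=C/C)[C@H](C(C)C)C[C@@H]1O | intermediate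
8 | tigloyl chloride ((E)-2-methylbut-2-enoyl chloride) | C/C=C(\C)C(=O)Cl | starting material
9 | (1R,4S,6S)-4-hydroxy-6-isopropyl-3-[(tigloyloxy)methyl]cyclohex-2-en-1-yl tiglate | C/C=C(\C)C(=O)OCC1=C[C@H](OC(=O)/C(C)=C/C)[C@H](C(C)C)C[C@@H]1O | intermediate
10 | (4R,5S)-5-isopropyl-4-(tigloyloxy)-2-[(tigloyloxy)methyl]cyclohex-2-en-1-one | C/C=C(\C)C(=O)OCC1=C[C@H](OC(=O)/C(C)=C/C)[C@H](C(C)C)CC1=O | intermediate
11 | sodium cross-conjugated dienolate of 10 (C1–O−, C1=C6; not isolated) | C/C=C(\C)C(=O)OCC1=C[C@H](OC(=O)/C(C)=C/C)[C@H](C(C)C)C=C1[O-].[Na+] | intermediate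
12 | (4S,5R,6R)-6-hydroxy-5-isopropyl-4-(tigloyloxy)-2-[(tigloyloxy)methyl]cyclohex-2-en-1-one | C/C=C(\C)C(=O)OCC1=C[C@H](OC(=O)/C(C)=C/C)[C@H](C(C)C)[C@@H](O)C1=O | target

Total step count: 6. Longest linear sequence: 6 steps (1 → 3 → 6 → 7 → 9 → 10 → 12).

Steps most likely to fail

Step 2. Several processes could erode the cascade:
- self-condensation of the donor enal;
- role reversal of the two enals;
- Mannich-type closure through C6 onto C7 instead of the aldol closure;
- dehydration and loss of tiglic acid with aromatisation;
- poor facial selectivity in the protonation at C4.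

The fallback separates role assignment from ring closure. It sets out from 3, which is enolised with TBSOTf/Et3N to (1E,3E)-4-(tert-butyldimethylsilyloxy)buta-1,3-dien-1-yl tiglate F1. This preformed nucleophile undergoes a vinylogous Mukaiyama–Michael addition to 4 under the same iminium catalyst with 2,4-dinitrobenzoic acid in wet CH2Cl2. That reaction should give 5, now isolated. Compound 5 is then closed by a PBu3-catalysed intramolecular Morita–Baylis–Hillman reaction, a Lewis-base closure that cannot follow the Mannich path. The wanted C4 epimer is separated, and the sequence returns to the route at 6.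

Step 6. The strong base could remove the γ-hydrogen at C4 instead, with expulsion of tiglate and aromatisation. The enolate could also add to the sulfonimine that forms during the oxidation. The fallback avoids a free enolate by a Rubottom oxidation and sets out from 10. Soft enolisation with TMSOTf/Et3N should give the 1-(trimethylsilyloxy)-1(6),2-diene F2. Dimethyldioxirane in acetone at −40 °C epoxidises the silyl enol ether face anti to isopropyl, and silyl migration gives the C6 trimethylsilyl ether F3. Aqueous citric acid in THF removes the silyl group, and the sequence returns to the route at 12.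

Step 4. Site selectivity could be lost through acylation of the secondary C1 hydroxyl or double acylation. The fallback differentiates the two hydroxyls before the second one exists and sets out from 6. The sequence would run as follows:
- TESCl/imidazole masks the only hydroxyl as triethylsilyl ether F4.
- Luche reduction gives primary alcohol F5.
- Compound 8 with pyridine and DMAP acylates the single free hydroxyl to give bis-tiglate silyl ether F6.
- AcOH/THF/H2O removes the silyl group, and the sequence returns to the route at 9.

Further compounds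
F1 | step 2 | (1E,3E)-4-(tert-butyldimethylsilyloxy)buta-1,3-dien-1-yl tiglate | C/C=C(\C)C(=O)O/C=C/C=C/O[Si](C)(C)C(C)(C)C
F2 | step 6 | (1R,6R)-6-isopropyl-3-[(tigloyloxy)methyl]-4-(trimethylsilyloxy)cyclohexa-2,4-dien-1-yl tiglate | C/C=C(\C)C(=O)OCC1=C[C@H](OC(=O)/C(C)=C/C)[C@H](C(C)C)C=C1O[Si](C)(C)C
F3 | step 6 | C6 trimethylsilyl ether of 12 | C/C=C(\C)C(=O)OCC1=C[C@H](OC(=O)/C(C)=C/C)[C@H](C(C)C)[C@@H](O[Si](C)(C)C)C1=O
F4 | step 4 | C1 triethylsilyl ether of 6 | O=CC1=C[C@H](OC(=O)/C(C)=C/C)[C@H](C(C)C)C[C@@H]1O[Si](CC)(CC)CC
F5 | step 4 | C1 triethylsilyl ether of 7 | OCC1=C[C@H](OC(=O)/C(C)=C/C)[C@H](C(C)C)C[C@@H]1O[Si](CC)(CC)CC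
F6 | step 4 | C1 triethylsilyl ether of 9 | C/C=C(\C)C(=O)OCC1=C[C@H](OC(=O)/C(C)=C/C)[C@H](C(C)C)C[C@@H]1O[Si](CC)(CC)CC
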